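**Plan**

1. Retrosynthesis: the C3–OH and benzylic C–H bonds go back to a 3-benzylidene oxolane (via its epoxide); the oxolane C2–C3 bond is cut to an O–CH2 radical and an aryl alkyne; the alkyne–ring B bond is cut (Sonogashira) to aryl iodide 19, which already carries the erythro glycerol aryl ether; the C4–C5 bond is cut to O-benzylvanillin and a chiral allenylzinc reagent.
2. Enabling feature (oxolane numbered O1, C2H2, C3(OH)(CH2-ring B), C4, C5-aryl; ring B is the central 2-methoxyphenoxy ring): C2 bears only O1 and two hydrogens, so it can arrive as the CH2 of a methoxymethyl acetal converted into an alkoxymethyl radical. C3 with its benzyl group is the hydrated, reduced form of an aryl alkyne, so one 5-exo-dig closure makes the ring and completes the carbon skeleton.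
3. Forward order: side chain built on 4-iodo-2-methoxyphenol (19); open-chain C5–C4 unit by propargylation (8); union by Sonogashira coupling (20); the oxolane, the only ring formed, closes in step 15; epoxidation, hydrogenolysis and desilylation finish.
4. Stereochemistry: C4 and C5 from (R)-glyceraldehyde acetonide through the mesylate (net inversion, anti addition); C3 from epoxidation anti to the C4 substituent; side-chain C2 from methyl (R)-glycerate by Mitsunobu inversion, side-chain C1 by Felkin–Anh Grignard addition.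

Key step: step 15

Remark: the E/Z mixture of 23 and the epimers of 24 at the oxirane CH are carried on unseparated, because that carbon becomes CH2 in step 17.

**Route**

Step 1
Reactants: 1 (R)-2,2-dimethyl-1,3-dioxolane-4-carbaldehyde
Product: 2 (S)-4-ethynyl-2,2-dimethyl-1,3-dioxolane
Conditions: dimethyl (1-diazo-2-oxopropyl)phosphonate, K2CO3, MeOH, 0 °C to rt
Reagents that add atoms: dimethyl (1-diazo-2-oxopropyl)phosphonate, CC(=O)C(=[N+]=[N-])P(=O)(OC)OC
Why: Seyferth–Gilbert homologation in its Ohira–Bestmann form converts the aldehyde into the terminal alkyne with one added carbon; the stereocenter is carried over from the chiral pool (R becomes S only through changed CIP ranks).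

Step 2
Reactants: 2 (S)-4-ethynyl-2,2-dimethyl-1,3-dioxolane
Product: 3 (S)-but-3-yne-1,2-diol
Conditions: acidic ion-exchange resin (Dowex 50W, H+ form), MeOH–H2O 9:1, rt
Reagents that add atoms: none
Why: Acid-catalysed acetal hydrolysis frees the 1,2-diol without touching the alkyne or the stereocenter.

Step 3
Reactants: 3 (S)-but-3-yne-1,2-diol
Product: 4 (S)-1-[(tert-butyldiphenylsilyl)oxy]but-3-yn-2-ol
Conditions: TBDPSCl (1.05 equiv), imidazole, CH2Cl2, 0 °C
Reagents that add atoms: tert-butyl(chloro)diphenylsilane, CC(C)(C)[Si](Cl)(c1ccccc1)c1ccccc1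
Why: Silylation with a bulky silyl chloride is selective for the primary hydroxyl, and the group later shields one face of the oxolane.

Step 4
Reactants: 4 (S)-1-[(tert-butyldiphenylsilyl)oxy]but-3-yn-2-ol
Product: 5 (S)-1-[(tert-butyldiphenylsilyl)oxy]but-3-yn-2-yl methanesulfonate
Conditions: MsCl, Et3N, CH2Cl2, −78 to 0 °C
Reagents that add atoms: methanesulfonyl chloride, CS(=O)(=O)Cl
Why: O-Sulfonylation with retention gives the propargylic leaving group needed for SN2′ oxidative addition.

Step 5
Reactants: 5 (S)-1-[(tert-butyldiphenylsilyl)oxy]but-3-yn-2-yl methanesulfonate; 6 4-(benzyloxy)-3-methoxybenzaldehyde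
Product: 8 (1S,2R)-1-[4-(benzyloxy)-3-methoxyphenyl]-2-{[(tert-butyldiphenylsilyl)oxy]methyl}but-3-yn-1-ol, via allenylzinc reagent 7 (not isolated)
Conditions: Pd(OAc)2 (5 mol %), PPh3 (5 mol %), Et2Zn (3 equiv), THF, −78 to −20 °C; NH4Cl work-up
Reagents that add atoms: none
Why: Palladium-catalysed propargylation of an aldehyde by an allenylzinc reagent made in situ from a propargylic mesylate: zerovalent palladium opens 5 anti (SN2′), transmetalation gives 7, and its cyclic SE2′ addition to 6 should give the anti homopropargylic alcohol, the CH(CH2OSi) center coming from the mesylate carbon with net inversion and the carbinol center from the anti-selective transition state.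

Step 6
Reactants: 8 (1S,2R)-1-[4-(benzyloxy)-3-methoxyphenyl]-2-{[(tert-butyldiphenylsilyl)oxy]methyl}but-3-yn-1-ol
Product: 9 methoxymethyl ether of 8
Conditions: MOMCl, i-Pr2NEt, Bu4NI (cat.), CH2Cl2, 0 °C to rt
Reagents that add atoms: chloromethyl methyl ether, COCCl
Why: O-Alkylation with the α-chloro ether gives the acetal whose CH2 becomes C2 of the oxolane; no stereocenter is touched.

Step 7
Reactants: 10 methyl (R)-2,2-dimethyl-1,3-dioxolane-4-carboxylate
Product: 11 methyl (R)-2,3-dihydroxypropanoate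
Conditions: acidic ion-exchange resin (Dowex 50W, H+ form), MeOH–H2O 9:1, rt
Reagents that add atoms: none
Why: Acid-catalysed acetal hydrolysis; methanol as solvent keeps the methyl ester intact.

Step 8
Reactants: 11 methyl (R)-2,3-dihydroxypropanoate
Product: 12 methyl (R)-3-[(tert-butyldimethylsilyl)oxy]-2-hydroxypropanoate
Conditions: TBSCl (1.0 equiv), imidazole, CH2Cl2, 0 °C
Reagents that add atoms: tert-butyl(chloro)dimethylsilane, CC(C)(C)[Si](C)(C)Cl
Why: Selective silylation of the primary hydroxyl leaves the α-hydroxy ester free for etherification.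

Step 9
Reactants: 12 methyl (R)-3-[(tert-butyldimethylsilyl)oxy]-2-hydroxypropanoate; 13 4-iodo-2-methoxyphenol
Product: 14 methyl (S)-3-[(tert-butyldimethylsilyl)oxy]-2-(4-iodo-2-methoxyphenoxy)propanoate
Conditions: PPh3, DIAD, THF, 0 °C to rt
Reagents that add atoms: none
Why: Mitsunobu etherification of an α-hydroxy ester by a phenol proceeds by SN2 with clean inversion, setting the aryloxy-bearing center as S.

Step 10
Reactants: 14 methyl (S)-3-[(tert-butyldimethylsilyl)oxy]-2-(4-iodo-2-methoxyphenoxy)propanoate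
Product: 15 (S)-3-[(tert-butyldimethylsilyl)oxy]-2-(4-iodo-2-methoxyphenoxy)propanal
Conditions: i-Bu2AlH (1.1 equiv), CH2Cl2, −78 °C; Rochelle salt work-up
Reagents that add atoms: none
Why: Partial reduction of the α-alkoxy ester stops at the aldehyde at low temperature because the tetrahedral aluminium hemiacetal persists until work-up; the cold conditions protect the α-stereocenter.

Step 11
Reactants: 15 (S)-3-[(tert-butyldimethylsilyl)oxy]-2-(4-iodo-2-methoxyphenoxy)propanal; 16 1-(benzyloxy)-4-bromo-2-methoxybenzene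
Product: 18 (1R,2S)-1-[4-(benzyloxy)-3-methoxyphenyl]-3-[(tert-butyldimethylsilyl)oxy]-2-(4-iodo-2-methoxyphenoxy)propan-1-ol, via arylmagnesium bromide 17 (not isolated)
Conditions: Mg, THF, 40 °C (16 to 17); then 15, THF, −78 °C; NH4Cl work-up
Reagents that add atoms: none
Why: Grignard addition to an α-aryloxy aldehyde under Felkin–Anh (non-chelation) control, with the aryloxy group anti to the incoming nucleophile, should give mainly the 1,2-anti (erythro) alcohol; halogen–magnesium exchange at the aryl iodide is slow at −78 °C.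

Step 12
Reactants: 18 (1R,2S)-1-[4-(benzyloxy)-3-methoxyphenyl]-3-[(tert-butyldimethylsilyl)oxy]-2-(4-iodo-2-methoxyphenoxy)propan-1-ol
Product: 19 (1R,2S)-1-[4-(benzyloxy)-3-methoxyphenyl]-1,3-bis[(tert-butyldimethylsilyl)oxy]-2-(4-iodo-2-methoxyphenoxy)propane (fragment 2)
Conditions: TBSOTf, 2,6-lutidine, CH2Cl2, −78 to 0 °C
Reagents that add atoms: tert-butyldimethylsilyl trifluoromethanesulfonate, CC(C)(C)[Si](C)(C)OS(=O)(=O)C(F)(F)F
Why: Silyl triflate silylation protects the hindered benzylic alcohol under non-ionizing, buffered conditions.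

Step 13
Reactants: 9 methoxymethyl ether of 8; 19 fragment 2
Product: 20 internal aryl alkyne (ring B joined to the alkyne terminus of 9)
Conditions: Pd(PPh3)2Cl2 (3 mol %), CuI (6 mol %), Et3N, THF, rt, degassed
Reagents that add atoms: none
Why: Sonogashira coupling of a terminal alkyne with an aryl iodide joins the two fragments under mild conditions that leave acetal, silyl and benzyl ethers intact.

Step 14
Reactants: 20 internal aryl alkyne
Product: 22 (phenylselanyl)methyl ether corresponding to 20, via bromomethyl ether 21 (not isolated)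
Conditions: Me2BBr (2 equiv), CH2Cl2, −78 °C; then PhSeH, i-Pr2NEt, −78 to 0 °C
Reagents that add atoms: benzeneselenol, [SeH]c1ccccc1
Why: Bromodimethylborane cleaves the methoxymethyl acetal at the unhindered methoxy oxygen to the α-bromo ether, which selenolate displaces (acetal exchange, SN substitution at the acetal carbon), giving the radical precursor without touching a stereocenter.

Step 15
Reactants: 22 (phenylselanyl)methyl ether
Product: 23 (4R,5S)-3-benzylidene oxolane (E/Z mixture)
Conditions: Bu3SnH (1.5 equiv), AIBN (0.2 equiv), syringe-pump addition over 6 h, benzene (0.01 M), 80 °C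
Reagents that add atoms: none
Why: The tributyltin radical abstracts the phenylselanyl group to give the nucleophilic alkoxymethyl radical O1–C2H2•, which adds to the proximal alkyne carbon (future C3); the resulting α-aryl vinyl radical takes hydrogen from Bu3SnH and the chain continues. The closest known reaction type is the tin hydride-mediated cyclization of alkoxymethyl radicals from (phenylselanyl)methyl ethers of homoallylic and homopropargylic alcohols to 3-substituted oxolanes. The oxolane closes in the 5-exo-dig mode. No stereocenter is formed: C4 and C5 are carried through unchanged, and the E/Z geometry of the benzylidene does not matter because both isomers converge in steps 16 and 17. The step needs 5-exo rather than 6-endo attack, which the short C–O bonds of the tether and the aryl stabilization of the vinyl radical secure. It also needs ring closure to outrun hydrogen transfer to the primary radical, which slow addition of Bu3SnH at high dilution secures.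

Step 16
Reactants: 23 (4R,5S)-3-benzylidene oxolane
Product: 24 (3S,4R,5S) spiro-epoxide (1,5-dioxaspiro[2.4]heptane; epimers at the oxirane CH)
Conditions: DMDO (1.2 equiv, acetone solution), CH2Cl2, −40 to 0 °C; crude product used directly
Reagents that add atoms: dimethyldioxirane, CC1(C)OO1
Why: Neutral electrophilic epoxidation of the electron-rich exocyclic styrene; oxygen should be delivered to the ring face anti to the adjacent C4 CH2OTBDPS group, which sets C3.

Step 17
Reactants: 24 (3S,4R,5S) spiro-epoxide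
Product: 25 tris-silyl ether of the target with both phenols free
Conditions: H2 (1 atm), Pd/C (10 %), NaHCO3, EtOAc–EtOH, rt
Reagents that add atoms: none
Why: Palladium-catalysed hydrogenolysis cleaves the benzylic C–O bond of the aryl oxirane (leaving the tertiary C3–OH with its configuration) and both phenolic benzyl ethers in one operation, while the silyl ethers and the slower cyclic benzylic ether should survive under buffered neutral conditions.

Step 18
Reactants: 25 tris-silyl ether of the target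
Product: 26 CNP0350466.2 (target)
Conditions: Bu4NF (6 equiv), AcOH (6 equiv), THF, rt to 40 °C
Reagents that add atoms: none
Why: Fluoride-mediated desilylation buffered with acetic acid removes the three silyl ethers without epimerizing or eliminating at the benzylic centers.

**Compound list**

1 | (R)-2,2-dimethyl-1,3-dioxolane-4-carbaldehyde | O=C[C@H]1COC(C)(C)O1 | starting material
2 | (S)-4-ethynyl-2,2-dimethyl-1,3-dioxolane | C#C[C@H]1COC(C)(C)O1 | intermediate
3 | (S)-but-3-yne-1,2-diol | C#C[C@H](O)CO | intermediate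
4 | (S)-1-[(tert-butyldiphenylsilyl)oxy]but-3-yn-2-ol | C#C[C@H](O)CO[Si](c1ccccc1)(c1ccccc1)C(C)(C)C | intermediate
5 | (S)-1-[(tert-butyldiphenylsilyl)oxy]but-3-yn-2-yl methanesulfonate | C#C[C@H](OS(C)(=O)=O)CO[Si](c1ccccc1)(c1ccccc1)C(C)(C)C | intermediate
6 | 4-(benzyloxy)-3-methoxybenzaldehyde | COc1cc(C=O)ccc1OCc1ccccc1 | starting material
7 | ethyl[(P)-4-[(tert-butyldiphenylsilyl)oxy]buta-1,2-dien-1-yl]zinc (formed in the flask) | CC[Zn]C([H])=[C@@]=C([H])CO[Si](c1ccccc1)(c1ccccc1)C(C)(C)C | intermediate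
8 | (1S,2R)-1-[4-(benzyloxy)-3-methoxyphenyl]-2-{[(tert-butyldiphenylsilyl)oxy]methyl}but-3-yn-1-ol | O[C@H](c1ccc(OCc2ccccc2)c(OC)c1)[C@H](C#C)CO[Si](c1ccccc1)(c1ccccc1)C(C)(C)C | intermediate
9 | methoxymethyl ether of 8: {[(2R)-2-{(S)-[4-(benzyloxy)-3-methoxyphenyl](methoxymethoxy)methyl}but-3-yn-1-yl]oxy}(tert-butyl)diphenylsilane | COCO[C@H](c1ccc(OCc2ccccc2)c(OC)c1)[C@H](C#C)CO[Si](c1ccccc1)(c1ccccc1)C(C)(C)C | intermediate
10 | methyl (R)-2,2-dimethyl-1,3-dioxolane-4-carboxylate | COC(=O)[C@H]1COC(C)(C)O1 | starting material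
11 | methyl (R)-2,3-dihydroxypropanoate | COC(=O)[C@H](O)CO | intermediate
12 | methyl (R)-3-[(tert-butyldimethylsilyl)oxy]-2-hydroxypropanoate | COC(=O)[C@H](O)CO[Si](C)(C)C(C)(C)C | intermediate
13 | 4-iodo-2-methoxyphenol | COc1cc(I)ccc1O | starting material
14 | methyl (S)-3-[(tert-butyldimethylsilyl)oxy]-2-(4-iodo-2-methoxyphenoxy)propanoate | COC(=O)[C@H](CO[Si](C)(C)C(C)(C)C)Oc1ccc(I)cc1OC | intermediate
15 | (S)-3-[(tert-butyldimethylsilyl)oxy]-2-(4-iodo-2-methoxyphenoxy)propanal | O=C[C@H](CO[Si](C)(C)C(C)(C)C)Oc1ccc(I)cc1OC | intermediate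
16 | 1-(benzyloxy)-4-bromo-2-methoxybenzene | COc1cc(Br)ccc1OCc1ccccc1 | starting material
17 | [4-(benzyloxy)-3-methoxyphenyl]magnesium bromide (formed in the flask) | COc1cc([Mg]Br)ccc1OCc1ccccc1 | intermediate
18 | (1R,2S)-1-[4-(benzyloxy)-3-methoxyphenyl]-3-[(tert-butyldimethylsilyl)oxy]-2-(4-iodo-2-methoxyphenoxy)propan-1-ol | COc1cc([C@@H](O)[C@H](CO[Si](C)(C)C(C)(C)C)Oc2ccc(I)cc2OC)ccc1OCc1ccccc1 | intermediate
19 | fragment 2: (1R,2S)-1-[4-(benzyloxy)-3-methoxyphenyl]-1,3-bis[(tert-butyldimethylsilyl)oxy]-2-(4-iodo-2-methoxyphenoxy)propane | COc1cc([C@@H](O[Si](C)(C)C(C)(C)C)[C@H](CO[Si](C)(C)C(C)(C)C)Oc2ccc(I)cc2OC)ccc1OCc1ccccc1 | intermediate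
20 | internal alkyne: the (1R,2S) bis-silyl side chain of 19 with ring B bound at C4 to C1 of a (3R,4S)-4-[4-(benzyloxy)-3-methoxyphenyl]-3-{[(tert-butyldiphenylsilyl)oxy]methyl}-4-(methoxymethoxy)but-1-yn-1-yl group | COc1cc([C@@H](O[Si](C)(C)C(C)(C)C)[C@H](CO[Si](C)(C)C(C)(C)C)Oc2ccc(C#C[C@H](CO[Si](c3ccccc3)(c3ccccc3)C(C)(C)C)[C@H](OCOC)c3ccc(OCc4ccccc4)c(OC)c3)cc2OC)ccc1OCc1ccccc1 | intermediate
21 | bromomethyl ether: 20 with OCH2OMe replaced by OCH2Br (formed in the flask) | COc1cc([C@@H](O[Si](C)(C)C(C)(C)C)[C@H](CO[Si](C)(C)C(C)(C)C)Oc2ccc(C#C[C@H](CO[Si](c3ccccc3)(c3ccccc3)C(C)(C)C)[C@H](OCBr)c3ccc(OCc4ccccc4)c(OC)c3)cc2OC)ccc1OCc1ccccc1 | intermediate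
22 | (phenylselanyl)methyl ether: 20 with OCH2OMe replaced by OCH2SePh | COc1cc([C@@H](O[Si](C)(C)C(C)(C)C)[C@H](CO[Si](C)(C)C(C)(C)C)Oc2ccc(C#C[C@H](CO[Si](c3ccccc3)(c3ccccc3)C(C)(C)C)[C@H](OC[Se]c3ccccc3)c3ccc(OCc4ccccc4)c(OC)c3)cc2OC)ccc1OCc1ccccc1 | intermediate
23 | (4R,5S)-5-[4-(benzyloxy)-3-methoxyphenyl]-4-{[(tert-butyldiphenylsilyl)oxy]methyl}-3-(ring B-methylidene)oxolane, ring B carrying the (1R,2S) bis-silyl side chain; E/Z mixture, alkene geometry left open | COc1cc([C@@H](O[Si](C)(C)C(C)(C)C)[C@H](CO[Si](C)(C)C(C)(C)C)Oc2ccc(C=C3CO[C@H](c4ccc(OCc5ccccc5)c(OC)c4)[C@H]3CO[Si](c4ccccc4)(c4ccccc4)C(C)(C)C)cc2OC)ccc1OCc1ccccc1 | intermediate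
24 | spiro-epoxide of 23: oxirane on the exocyclic alkene, oxolane centers (3S,4R,5S), oxirane oxygen anti to the C4 CH2OTBDPS group; oxirane CH left open | COc1cc([C@@H](O[Si](C)(C)C(C)(C)C)[C@H](CO[Si](C)(C)C(C)(C)C)Oc2ccc(C6O[C@@]63CO[C@H](c4ccc(OCc5ccccc5)c(OC)c4)[C@H]3CO[Si](c4ccccc4)(c4ccccc4)C(C)(C)C)cc2OC)ccc1OCc1ccccc1 | intermediate
25 | target with the side-chain 1-OH and 3-OH as TBS ethers and the oxolane CH2OH as TBDPS ether; both phenols free | COc1cc([C@@H](O[Si](C)(C)C(C)(C)C)[C@H](CO[Si](C)(C)C(C)(C)C)Oc2ccc(C[C@@]3(O)CO[C@H](c4ccc(O)c(OC)c4)[C@H]3CO[Si](c4ccccc4)(c4ccccc4)C(C)(C)C)cc2OC)ccc1O | intermediate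
26 | CNP0350466.2: (1R,2S)-1-(4-hydroxy-3-methoxyphenyl)-2-[4-{[(3S,4R,5S)-3-hydroxy-5-(4-hydroxy-3-methoxyphenyl)-4-(hydroxymethyl)oxolan-3-yl]methyl}-2-methoxyphenoxy]propane-1,3-diol | COc1cc([C@@H](O)[C@H](CO)Oc2ccc(C[C@@]3(O)CO[C@H](c4ccc(O)c(OC)c4)[C@H]3CO)cc2OC)ccc1O | target

**Count and risks**

Total step count: 18. Longest linear sequence: 12 steps (steps 1–6 and 13–18; the branch through steps 7–12 is equally long).

Steps most likely to fail:

1. Step 15. Hydrogen transfer to the alkoxymethyl radical may precede ring closure, or the O–CH2 radical may fragment to formaldehyde and a benzylic radical. The fallback closes the same bond by a polar route. It sets out from 20, which is converted with Me2BBr into 21 as in step 14. Instead of adding selenol, ZnBr2 (or SnBr4) in CH2Cl2 at −78 °C ionizes 21 to the oxocarbenium ion. An alkyne Prins-type 5-exo-dig closure follows, and bromide traps the aryl-stabilized vinyl cation to give the (4R,5S)-3-(α-bromobenzylidene)oxolane F1. Reduction of the vinyl bromide with Bu3SnH and Pd(PPh3)4 (zerovalent palladium) returns to the route at 23.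

2. Step 14. In the fully assembled substrate the boron Lewis acid may cleave silyl ethers, ionize the benzylic C–O bonds of the electron-rich arenes, or add across the alkyne. The fallback does the acetal exchange before the union. It sets out from 9: Me2BBr at −78 °C gives the bromomethyl ether F2, and PhSeH with i-Pr2NEt gives the (phenylselanyl)methyl ether F3. Sonogashira coupling of F3 with 19 under the conditions of step 13 returns to the route at 22.

3. Step 5. Anti selectivity may be eroded with an aromatic aldehyde, the allenylmetal may partly racemize, or the silyloxy group may be lost by β-elimination from the propargyl form of the zinc reagent. The fallback sets both centers with an auxiliary and sets out from 6.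
   - (S)-4-Benzyloxazolidin-2-one is N-acylated (n-BuLi, crotonyl chloride) to (S)-4-benzyl-3-[(E)-but-2-enoyl]oxazolidin-2-one F4.
   - Its boron dienolate (Bu2BOTf, Et3N, CH2Cl2, −78 °C) adds to 6 at the α-carbon in an Evans syn-aldol reaction to give the α-vinyl aldol adduct F5.
   - LiBH4 removes the auxiliary to give (1S,2R)-1-[4-(benzyloxy)-3-methoxyphenyl]-2-ethenylpropane-1,3-diol F6.
   - TBDPSCl and imidazole give the primary silyl ether F7; MOMCl and i-Pr2NEt give the methoxymethyl ether F8.
   - OsO4 (cat.), NaIO4 and 2,6-lutidine cleave the vinyl group to the aldehyde F9.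
   - Ohira–Bestmann homologation returns to the route at 9.

Further compounds
F1 | step 15 | (4R,5S)-3-(α-bromobenzylidene)oxolane: 23 with bromine on the exocyclic alkene carbon that bears ring B (E/Z mixture) | COc1cc([C@@H](O[Si](C)(C)C(C)(C)C)[C@H](CO[Si](C)(C)C(C)(C)C)Oc2ccc(C(Br)=C3CO[C@H](c4ccc(OCc5ccccc5)c(OC)c4)[C@H]3CO[Si](c4ccccc4)(c4ccccc4)C(C)(C)C)cc2OC)ccc1OCc1ccccc1
F2 | step 14 | bromomethyl ether of 8: 9 with OCH2OMe replaced by OCH2Br | BrCO[C@H](c1ccc(OCc2ccccc2)c(OC)c1)[C@H](C#C)CO[Si](c1ccccc1)(c1ccccc1)C(C)(C)C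
F3 | step 14 | (phenylselanyl)methyl ether of 8 | c1ccc(cc1)[Se]CO[C@H](c1ccc(OCc2ccccc2)c(OC)c1)[C@H](C#C)CO[Si](c1ccccc1)(c1ccccc1)C(C)(C)C
F4 | step 5 | (S)-4-benzyl-3-[(E)-but-2-enoyl]oxazolidin-2-one | C/C=C/C(=O)N1[C@@H](Cc2ccccc2)COC1=O
F5 | step 5 | (S)-4-benzyl-3-{(2S,3S)-3-[4-(benzyloxy)-3-methoxyphenyl]-2-ethenyl-3-hydroxypropanoyl}oxazolidin-2-one | O[C@H](c1ccc(OCc2ccccc2)c(OC)c1)[C@H](C=C)C(=O)N1[C@@H](Cc2ccccc2)COC1=O
F6 | step 5 | (1S,2R)-1-[4-(benzyloxy)-3-methoxyphenyl]-2-ethenylpropane-1,3-diol | O[C@H](c1ccc(OCc2ccccc2)c(OC)c1)[C@H](C=C)CO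
F7 | step 5 | (1S,2R)-1-[4-(benzyloxy)-3-methoxyphenyl]-2-{[(tert-butyldiphenylsilyl)oxy]methyl}but-3-en-1-ol | O[C@H](c1ccc(OCc2ccccc2)c(OC)c1)[C@H](C=C)CO[Si](c1ccccc1)(c1ccccc1)C(C)(C)C
F8 | step 5 | methoxymethyl ether of F7 | COCO[C@H](c1ccc(OCc2ccccc2)c(OC)c1)[C@H](C=C)CO[Si](c1ccccc1)(c1ccccc1)C(C)(C)C
F9 | step 5 | (2R,3S)-3-[4-(benzyloxy)-3-methoxyphenyl]-2-{[(tert-butyldiphenylsilyl)oxy]methyl}-3-(methoxymethoxy)propanal | COCO[C@H](c1ccc(OCc2ccccc2)c(OC)c1)[C@H](C=O)CO[Si](c1ccccc1)(c1ccccc1)C(C)(C)C
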